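## Retrosynthetic overview

1. The target is an erythro 2,3-dimethylbutane with ring A (4-hydroxy-3-methoxyphenyl) on one terminal CH2 and ring B (4-hydroxy-3,5-dimethoxyphenyl) on the other. No ring is formed in the route: both arenes are bought and carried as benzyl ethers until a final hydrogenolysis.
2. Key disconnection: the bond between the benzylic CH2 of ring B and the neighbouring methyl-bearing CH. An α-lithiated benzylic carbamate and a secondary C–B carbon, both nucleophilic, are joined by lithiation–borylation (1,2-metallate rearrangement); the boron left on the benzylic carbon is then replaced by H.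
3. Enabling feature: the CH2 next to ring B is benzylic, so its O-carbamate can be lithiated there and the C–B bond formed there can be protonolysed. The adjacent CH(CH3) can carry boron as a configurationally defined secondary boronic ester that migrates with retention.
4. Fragment 1 (ring A, both stereocentres): the ring-A benzylboronic ester is homologated twice with (S)-1-lithioethyl carbenoids made with (−)-sparteine, first the carbamate and then the 2,4,6-triisopropylbenzoate, under reagent control.
5. Fragment 2 (ring B): syringyl alcohol, O-benzylated on the phenol and carbamoylated on the benzylic alcohol.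

Key step: step 7

Assumption: the boron-bearing benzylic carbon made in step 7 forms as both epimers; this is accepted because step 8 turns that carbon into CH2. Ethyl N,N-diisopropylcarbamate, ethyl 2,4,6-triisopropylbenzoate and (−)-sparteine are taken as purchasable.

## Route

Step 1
Reactants: 1 [4-(benzyloxy)-3-methoxyphenyl]methanol
Product: 2 1-(benzyloxy)-4-(chloromethyl)-2-methoxybenzene
Conditions: SOCl2, CH2Cl2, 0 °C to rt
Reagents that add atoms: thionyl chloride, O=S(Cl)Cl
Why: Chlorodehydroxylation of an electron-rich benzylic alcohol through its chlorosulfite should be fast and leaves the aryl benzyl ether untouched.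

Step 2
Reactants: 2 1-(benzyloxy)-4-(chloromethyl)-2-methoxybenzene
Product: 3 2-[4-(benzyloxy)-3-methoxybenzyl]-4,4,5,5-tetramethyl-1,3,2-dioxaborolane
Conditions: B2pin2, Pd(dba)2 (cat.), P(4-MeOC6H4)3, KOAc, toluene, 50 °C
Reagents that add atoms: bis(pinacolato)diboron, CC1(C)OB(OC1(C)C)B1OC(C)(C)C(C)(C)O1
Why: Miyaura borylation of a benzylic chloride, in which zerovalent palladium inserts into the C–Cl bond, the acetate-activated diboron transmetalates and reductive elimination gives the benzylboronic ester.

Step 3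
Reactants: 4 ethyl N,N-diisopropylcarbamate; 3 2-[4-(benzyloxy)-3-methoxybenzyl]-4,4,5,5-tetramethyl-1,3,2-dioxaborolane
Product: 7 2-[(2R)-1-[4-(benzyloxy)-3-methoxyphenyl]propan-2-yl]-4,4,5,5-tetramethyl-1,3,2-dioxaborolane, via lithiated carbamate 5 (not isolated), via boronate complex 6 (not isolated)
Conditions: 4 (1.3 equiv), s-BuLi (1.2 equiv), (−)-sparteine (1.2 equiv), Et2O, −78 °C, 5 h; then 3, −78 °C, 1 h; then MgBr2·OEt2, reflux, 16 h
Reagents that add atoms: none
Why: Lithiation–borylation (carbenoid homologation of a boronic ester, a 1,2-metallate rearrangement of the Matteson type), in which the sparteine-bound base removes the pro-S proton of 4, the configurationally stable (S)-organolithium 5 adds to boron with retention and the benzyl group shifts anti to the leaving carbamate with inversion at carbon, so the (R) methyl-bearing centre is set by the reagent.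

Step 4
Reactants: 8 ethyl 2,4,6-triisopropylbenzoate; 7 2-[(2R)-1-[4-(benzyloxy)-3-methoxyphenyl]propan-2-yl]-4,4,5,5-tetramethyl-1,3,2-dioxaborolane
Product: 11 2-[(2R,3R)-4-[4-(benzyloxy)-3-methoxyphenyl]-3-methylbutan-2-yl]-4,4,5,5-tetramethyl-1,3,2-dioxaborolane, via lithiated benzoate 9 (not isolated), via boronate complex 10 (not isolated)
Conditions: 8 (1.5 equiv), s-BuLi (1.4 equiv), (−)-sparteine (1.4 equiv), Et2O, −78 °C, 5 h; then 7, −78 °C, 2 h; then warm to rt and reflux, 16 h
Reagents that add atoms: none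
Why: A second lithiation–borylation, now with the (S)-1-lithioethyl 2,4,6-triisopropylbenzoate 9 because the hindered benzoate is the better leaving group and should let the 1,2-shift from the branched boronate 10 proceed without a Lewis acid; the secondary alkyl group of 7 migrates with retention and the new C–B centre is again fixed by the reagent (inversion at the carbenoid carbon), so two insertions of the same sense should give the erythro (2R,3R) array.

Step 5
Reactants: 12 4-(hydroxymethyl)-2,6-dimethoxyphenol (syringyl alcohol)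
Product: 13 [4-(benzyloxy)-3,5-dimethoxyphenyl]methanol
Conditions: BnBr, K2CO3, DMF, rt
Reagents that add atoms: benzyl bromide, BrCc1ccccc1
Why: Williamson ether synthesis that should be chemoselective because only the phenol is deprotonated by carbonate, and the mild temperature avoids loss of the benzylic hydroxyl through a quinone methide.

Step 6
Reactants: 13 [4-(benzyloxy)-3,5-dimethoxyphenyl]methanol
Product: 14 4-(benzyloxy)-3,5-dimethoxybenzyl N,N-diisopropylcarbamate
Conditions: NaH, THF, 0 °C; then N,N-diisopropylcarbamoyl chloride, 0 °C to 60 °C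
Reagents that add atoms: N,N-diisopropylcarbamoyl chloride, CC(C)N(C(C)C)C(=O)Cl
Why: O-Carbamoylation of the sodium alkoxide by acyl substitution installs the group that later directs lithiation and serves as the leaving group.

Step 7
Reactants: 14 4-(benzyloxy)-3,5-dimethoxybenzyl N,N-diisopropylcarbamate; 11 2-[(2R,3R)-4-[4-(benzyloxy)-3-methoxyphenyl]-3-methylbutan-2-yl]-4,4,5,5-tetramethyl-1,3,2-dioxaborolane
Product: 17 2-[(2S,3R)-1-[4-(benzyloxy)-3,5-dimethoxyphenyl]-4-[4-(benzyloxy)-3-methoxyphenyl]-2,3-dimethylbutyl]-4,4,5,5-tetramethyl-1,3,2-dioxaborolane (both epimers at C1), via lithiated benzylic carbamate 15 (not isolated), via boronate complex 16 (not isolated)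
Conditions: 14 (1.3 equiv), s-BuLi (1.25 equiv), TMEDA, Et2O, −78 °C, 30 min; then 11 (1.0 equiv) in Et2O, −78 °C, 2 h; then warm to rt, 16 h
Reagents that add atoms: none
Why: s-BuLi/TMEDA should remove a benzylic proton of 14 next to the carbamate oxygen to give the dipole-stabilised carbanion 15, which adds to the vacant orbital on boron of 11 to form boronate 16; on warming, the secondary alkyl group shifts from boron to carbon anti to the departing carbamate, so two carbons that are both nucleophilic (C–Li and C–B) end up bonded. The closest known reaction type is the lithiation–borylation of benzylic carbamates with secondary alkyl pinacol boronic esters, a 1,2-metallate rearrangement of the Matteson type. No ring is closed. The migrating carbon keeps its configuration because the 1,2-shift is concerted and suprafacial at that carbon, so the C–B centre of 11 is carried into 17 with the same spatial arrangement (its descriptor changes from R to S only through the priority rules) and the neighbouring methyl-bearing centre is not touched. The new boron-bearing benzylic carbon forms as both epimers without control, which is harmless because step 8 makes it a CH2 group. The step needs α-lithiation at the carbamate CH2 rather than on ring B or at the benzyl ether, which the complex-induced proximity effect of the carbamate carbonyl and the benzylic acidity should secure (both positions ortho to the protected phenol oxygen carry methoxy groups), and it needs carbon rather than oxygen migration, which the good carbamate leaving group on a benzylic carbon favours.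

Step 8
Reactants: 17 2-[(2S,3R)-1-[4-(benzyloxy)-3,5-dimethoxyphenyl]-4-[4-(benzyloxy)-3-methoxyphenyl]-2,3-dimethylbutyl]-4,4,5,5-tetramethyl-1,3,2-dioxaborolane (both epimers at C1)
Product: 18 2-(benzyloxy)-5-[(2S,3R)-4-[4-(benzyloxy)-3-methoxyphenyl]-2,3-dimethylbutyl]-1,3-dimethoxybenzene
Conditions: Bu4NF·3H2O (3 equiv), toluene, 60 °C
Reagents that add atoms: none
Why: Fluoride-promoted protodeboronation of a benzylic boronic ester, in which the fluoroboronate breaks its C–B bond with protonation by the water of hydration at the carbon stabilised by ring B, so both epimers of 17 should converge on one compound while the two non-benzylic stereocentres stay untouched.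

Step 9
Reactants: 18 2-(benzyloxy)-5-[(2S,3R)-4-[4-(benzyloxy)-3-methoxyphenyl]-2,3-dimethylbutyl]-1,3-dimethoxybenzene
Product: 19 4-[(2S,3R)-4-(4-hydroxy-3-methoxyphenyl)-2,3-dimethylbutyl]-2,6-dimethoxyphenol
Conditions: H2 (1 atm), Pd/C, EtOAc/EtOH, rt
Reagents that add atoms: none
Why: Hydrogenolysis of both aryl benzyl ethers over palladium should free the two phenols without touching the methyl ethers or the stereocentres, neither of which is benzylic.

## Compound list

1 | [4-(benzyloxy)-3-methoxyphenyl]methanol | COc1cc(CO)ccc1OCc1ccccc1 | starting material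
2 | 1-(benzyloxy)-4-(chloromethyl)-2-methoxybenzene | COc1cc(CCl)ccc1OCc1ccccc1 | intermediate
3 | 2-[4-(benzyloxy)-3-methoxybenzyl]-4,4,5,5-tetramethyl-1,3,2-dioxaborolane | COc1cc(CB2OC(C)(C)C(C)(C)O2)ccc1OCc1ccccc1 | intermediate
4 | ethyl N,N-diisopropylcarbamate | CCOC(=O)N(C(C)C)C(C)C | starting material
5 | (S)-1-lithioethyl N,N-diisopropylcarbamate, as its (−)-sparteine complex (ligand not drawn) | C[C@H]([Li])OC(=O)N(C(C)C)C(C)C | intermediate (not isolated)
6 | lithium [4-(benzyloxy)-3-methoxybenzyl][(1S)-1-(diisopropylcarbamoyloxy)ethyl]pinacolatoborate | [Li+].C[C@H]([B-]1(Cc2ccc(OCc3ccccc3)c(OC)c2)OC(C)(C)C(C)(C)O1)OC(=O)N(C(C)C)C(C)C | intermediate (not isolated)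
7 | 2-[(2R)-1-[4-(benzyloxy)-3-methoxyphenyl]propan-2-yl]-4,4,5,5-tetramethyl-1,3,2-dioxaborolane | COc1cc(C[C@@H](C)B2OC(C)(C)C(C)(C)O2)ccc1OCc1ccccc1 | intermediate
8 | ethyl 2,4,6-triisopropylbenzoate | CCOC(=O)c1c(C(C)C)cc(C(C)C)cc1C(C)C | starting material
9 | (S)-1-lithioethyl 2,4,6-triisopropylbenzoate, as its (−)-sparteine complex (ligand not drawn) | C[C@H]([Li])OC(=O)c1c(C(C)C)cc(C(C)C)cc1C(C)C | intermediate (not isolated)
10 | lithium [(2R)-1-[4-(benzyloxy)-3-methoxyphenyl]propan-2-yl][(1S)-1-(2,4,6-triisopropylbenzoyloxy)ethyl]pinacolatoborate | [Li+].C[C@H]([B-]1([C@H](C)Cc2ccc(OCc3ccccc3)c(OC)c2)OC(C)(C)C(C)(C)O1)OC(=O)c1c(C(C)C)cc(C(C)C)cc1C(C)C | intermediate (not isolated)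
11 | 2-[(2R,3R)-4-[4-(benzyloxy)-3-methoxyphenyl]-3-methylbutan-2-yl]-4,4,5,5-tetramethyl-1,3,2-dioxaborolane | C[C@@H](B1OC(C)(C)C(C)(C)O1)[C@H](C)Cc1ccc(OCc2ccccc2)c(OC)c1 | intermediate
12 | 4-(hydroxymethyl)-2,6-dimethoxyphenol (syringyl alcohol) | COc1cc(CO)cc(OC)c1O | starting material
13 | [4-(benzyloxy)-3,5-dimethoxyphenyl]methanol | COc1cc(CO)cc(OC)c1OCc1ccccc1 | intermediate
14 | 4-(benzyloxy)-3,5-dimethoxybenzyl N,N-diisopropylcarbamate | COc1cc(COC(=O)N(C(C)C)C(C)C)cc(OC)c1OCc1ccccc1 | intermediate
15 | [4-(benzyloxy)-3,5-dimethoxyphenyl](lithio)methyl N,N-diisopropylcarbamate, TMEDA complex, racemic and configurationally labile (ligand not drawn) | COc1cc(C([Li])OC(=O)N(C(C)C)C(C)C)cc(OC)c1OCc1ccccc1 | intermediate (not isolated)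
16 | lithium [[4-(benzyloxy)-3,5-dimethoxyphenyl](diisopropylcarbamoyloxy)methyl][(2R,3R)-4-[4-(benzyloxy)-3-methoxyphenyl]-3-methylbutan-2-yl]pinacolatoborate (both epimers at the carbamate carbon) | [Li+].COc1cc(C(OC(=O)N(C(C)C)C(C)C)[B-]2([C@H](C)[C@H](C)Cc3ccc(OCc4ccccc4)c(OC)c3)OC(C)(C)C(C)(C)O2)cc(OC)c1OCc1ccccc1 | intermediate (not isolated)
17 | 2-[(2S,3R)-1-[4-(benzyloxy)-3,5-dimethoxyphenyl]-4-[4-(benzyloxy)-3-methoxyphenyl]-2,3-dimethylbutyl]-4,4,5,5-tetramethyl-1,3,2-dioxaborolane (both epimers at C1) | COc1cc(C(B2OC(C)(C)C(C)(C)O2)[C@H](C)[C@H](C)Cc2ccc(OCc3ccccc3)c(OC)c2)cc(OC)c1OCc1ccccc1 | intermediate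
18 | 2-(benzyloxy)-5-[(2S,3R)-4-[4-(benzyloxy)-3-methoxyphenyl]-2,3-dimethylbutyl]-1,3-dimethoxybenzene | COc1cc(C[C@H](C)[C@H](C)Cc2ccc(OCc3ccccc3)c(OC)c2)cc(OC)c1OCc1ccccc1 | intermediate
19 | 4-[(2S,3R)-4-(4-hydroxy-3-methoxyphenyl)-2,3-dimethylbutyl]-2,6-dimethoxyphenol | COc1cc(C[C@@H](C)[C@@H](C)Cc2cc(OC)c(O)c(OC)c2)ccc1O | target

## Step count and risks

Total steps: 9. Longest linear sequence: 7 steps (steps 1, 2, 3, 4, 7, 8, 9).

Steps most likely to fail:

Step 7 (key step). The lithiated carbamate 15 may be captured only slowly or reversibly by the α-branched boron of 11, or metalation may stray to ring B or to the benzyl ether, so that little boronate forms. Fallback: the union is moved by one carbon. Setting out from 11, Matteson homologation with chloromethyllithium (BrCH2Cl, n-BuLi, THF, −78 °C to rt) should pass through the lithium chloromethyl boronate complex F1 and give, with retention at the migrating carbon, the primary boronic ester 2-[(2S,3R)-4-[4-(benzyloxy)-3-methoxyphenyl]-2,3-dimethylbutyl]-4,4,5,5-tetramethyl-1,3,2-dioxaborolane F2. Suzuki–Miyaura coupling of F2 (Pd(OAc)2, di(1-adamantyl)-n-butylphosphine, LiOt-Bu, dioxane/H2O, 100 °C) with 5-bromo-2-(benzyloxy)-1,3-dimethoxybenzene F3, itself made from commercial 4-bromo-2,6-dimethoxyphenol (BnBr, K2CO3, DMF), should come back to the route at 18. The bond made is then the aryl–CH2 bond of ring B.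

Step 8. Protonolysis of the C–B bond at a hindered secondary benzylic carbon on an alkoxy-rich ring may be slow, so that 17 stays unchanged or is oxidised on handling. Fallback: setting out from 17, oxidation with NaBO3·4H2O (THF/H2O, rt) should give, with retention, (2R,3R)-1-[4-(benzyloxy)-3,5-dimethoxyphenyl]-4-[4-(benzyloxy)-3-methoxyphenyl]-2,3-dimethylbutan-1-ol F4 (both epimers at C1). Its S-methyl xanthate F5 (NaH, CS2, then MeI, THF) should then undergo Barton–McCombie deoxygenation (Bu3SnH, AIBN, toluene, 80 °C) and come back to the route at 18. The radical path avoids a benzylic cation, which would cyclise onto ring A.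

Step 4. The second carbenoid insertion may stall at boronate formation because the boron of 7 sits on a branched secondary carbon, or reagent control may be eroded by the existing centre. Fallback: the roles are exchanged, so that the chain becomes the carbenoid and an unhindered boronic ester delivers the methyl group. Setting out from 7, chloromethyllithium (BrCH2Cl, n-BuLi, THF, −78 °C to rt) should give, through the lithium chloromethyl boronate complex F6, the primary boronic ester 2-[(2S)-3-[4-(benzyloxy)-3-methoxyphenyl]-2-methylpropyl]-4,4,5,5-tetramethyl-1,3,2-dioxaborolane F7. F7 is oxidised in the same flask (NaOH, H2O2) to (2R)-3-[4-(benzyloxy)-3-methoxyphenyl]-2-methylpropan-1-ol F8. Mitsunobu esterification (2,4,6-triisopropylbenzoic acid, PPh3, DIAD, THF) gives (2R)-3-[4-(benzyloxy)-3-methoxyphenyl]-2-methylpropyl 2,4,6-triisopropylbenzoate F9. s-BuLi/(+)-sparteine (Et2O, −78 °C) should give the (1R,2R)-1-lithio benzoate F10, which methylboronic acid pinacol ester traps as the lithium methylboronate complex F11. The 1,2-shift of methyl with inversion at carbon (warm to reflux) comes back to the route at 11.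

## Further compounds

F1 | step 7 | lithium (chloromethyl)[(2R,3R)-4-[4-(benzyloxy)-3-methoxyphenyl]-3-methylbutan-2-yl]pinacolatoborate | [Li+].ClC[B-]1(OC(C)(C)C(C)(C)O1)[C@H](C)[C@H](C)Cc1ccc(OCc2ccccc2)c(OC)c1
F2 | step 7 | 2-[(2S,3R)-4-[4-(benzyloxy)-3-methoxyphenyl]-2,3-dimethylbutyl]-4,4,5,5-tetramethyl-1,3,2-dioxaborolane | C[C@@H](CB1OC(C)(C)C(C)(C)O1)[C@H](C)Cc1ccc(OCc2ccccc2)c(OC)c1
F3 | step 7 | 5-bromo-2-(benzyloxy)-1,3-dimethoxybenzene | COc1cc(Br)cc(OC)c1OCc1ccccc1
F4 | step 8 | (2R,3R)-1-[4-(benzyloxy)-3,5-dimethoxyphenyl]-4-[4-(benzyloxy)-3-methoxyphenyl]-2,3-dimethylbutan-1-ol (both epimers at C1) | COc1cc(C(O)[C@H](C)[C@H](C)Cc2ccc(OCc3ccccc3)c(OC)c2)cc(OC)c1OCc1ccccc1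
F5 | step 8 | O-[(2R,3R)-1-[4-(benzyloxy)-3,5-dimethoxyphenyl]-4-[4-(benzyloxy)-3-methoxyphenyl]-2,3-dimethylbutyl] S-methyl carbonodithioate (both epimers at C1) | COc1cc(C(OC(=S)SC)[C@H](C)[C@H](C)Cc2ccc(OCc3ccccc3)c(OC)c2)cc(OC)c1OCc1ccccc1
F6 | step 4 | lithium (chloromethyl)[(2R)-1-[4-(benzyloxy)-3-methoxyphenyl]propan-2-yl]pinacolatoborate | [Li+].ClC[B-]1(OC(C)(C)C(C)(C)O1)[C@H](C)Cc1ccc(OCc2ccccc2)c(OC)c1
F7 | step 4 | 2-[(2S)-3-[4-(benzyloxy)-3-methoxyphenyl]-2-methylpropyl]-4,4,5,5-tetramethyl-1,3,2-dioxaborolane | COc1cc(C[C@@H](C)CB2OC(C)(C)C(C)(C)O2)ccc1OCc1ccccc1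
F8 | step 4 | (2R)-3-[4-(benzyloxy)-3-methoxyphenyl]-2-methylpropan-1-ol | COc1cc(C[C@@H](C)CO)ccc1OCc1ccccc1
F9 | step 4 | (2R)-3-[4-(benzyloxy)-3-methoxyphenyl]-2-methylpropyl 2,4,6-triisopropylbenzoate | COc1cc(C[C@@H](C)COC(=O)c2c(C(C)C)cc(C(C)C)cc2C(C)C)ccc1OCc1ccccc1
F10 | step 4 | (1R,2R)-3-[4-(benzyloxy)-3-methoxyphenyl]-1-lithio-2-methylpropyl 2,4,6-triisopropylbenzoate, as its (+)-sparteine complex (ligand not drawn) | COc1cc(C[C@@H](C)[C@@H]([Li])OC(=O)c2c(C(C)C)cc(C(C)C)cc2C(C)C)ccc1OCc1ccccc1
F11 | step 4 | lithium methyl[(1R,2R)-3-[4-(benzyloxy)-3-methoxyphenyl]-2-methyl-1-(2,4,6-triisopropylbenzoyloxy)propyl]pinacolatoborate | [Li+].COc1cc(C[C@@H](C)[C@@H]([B-]2(C)OC(C)(C)C(C)(C)O2)OC(=O)c2c(C(C)C)cc(C(C)C)cc2C(C)C)ccc1OCc1ccccc1
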